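The route rests on cutting the bond between C4, the tertiary carbinol carbon of the epoxycyclohexenone (ring A), and C1', the first vinylic carbon of the lower trienamide. In one operation a complete (E,E,E)-trienyllithium adds to the C4 ketone of an enantioenriched 5,6-epoxyquinone C1 dimethyl ketal that already bears the upper trienamide. The hydroxycyclopentenone (ring B) O–H and amide N–H of the nucleophile are masked merely as lithium salts. The step exploits the cup-shaped 7-oxabicyclo[4.1.0]heptenone. The C5–C6 oxirane oxygen blocks one face of C4=O, so C4 is set with hydroxyl syn to the epoxide, while the C1 ketal leaves C4 as the only ketone. Ketal hydrolysis then finishes the synthesis.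

Key step: step 11

Numbering used: in ring A, C1 is the ketone (ketal) carbon, C2 bears the amide nitrogen, C3 is =CH, C4 is the carbinol (ketone) carbon, and C5 and C6 are the oxirane carbons. C1' to C7' is the lower chain counted from ring A.

Assumption: the cinchonine-derived phase-transfer catalyst is taken to deliver the (5R,6S)-epoxide. Should the sense prove opposite, the pseudoenantiomeric N-benzylcinchonidinium chloride takes its place.

Step 1
Reactants: 1 (E)-4-methylpent-2-enal; 2 triethyl 4-phosphonocrotonate [ethyl (E)-4-(diethoxyphosphoryl)but-2-enoate]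
Product: 4 ethyl (2E,4E,6E)-8-methylnona-2,4,6-trienoate, via lithiated phosphonate 3 (not isolated)
Conditions: 2, LiN(SiMe3)2, THF, −78 °C; then 1, −78 → 0 °C
Reagents that add atoms: none
Why: Vinylogous Horner–Wadsworth–Emmons olefination, in which the delocalised anion 3 should react through its α-carbon with the aldehyde and collapse to the new E C4=C5 alkene, while the E alkenes brought in by 1 and 2 are untouched.

Step 2
Reactants: 4 ethyl (2E,4E,6E)-8-methylnona-2,4,6-trienoate; 5 3-amino-4-methoxyphenol
Product: 7 (2E,4E,6E)-N-(5-hydroxy-2-methoxyphenyl)-8-methylnona-2,4,6-trienamide, via aluminium anilide 6 (not isolated)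
Conditions: 5, AlMe3 (2.2 equiv), toluene, 0 °C → rt; then 4, 60 °C; aq KNaC4H4O6 work-up
Reagents that add atoms: none
Why: Aluminium-amide (Weinreb-type) aminolysis of an ester, in which AlMe3 metalates both acidic groups of 5 and only the Al–N unit of 6 transfers to the ester carbonyl, so the anilide should form without a saponification step and without O-acylation.

Step 3
Reactants: 7 (2E,4E,6E)-N-(5-hydroxy-2-methoxyphenyl)-8-methylnona-2,4,6-trienamide
Product: 8 (2E,4E,6E)-N-(6,6-dimethoxy-3-oxocyclohexa-1,4-dien-1-yl)-8-methylnona-2,4,6-trienamide (quinone C1 monoketal)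
Conditions: PhI(OAc)2, MeOH, 0 °C
Reagents that add atoms: methanol, CO
Why: Hypervalent-iodine oxidative dearomatisation of a 4-methoxyphenol, in which ligand exchange at the phenol oxygen, loss of PhI and capture of the para carbon by methanol should place the ketal next to the amide-bearing carbon, the electron-poor triene being inert.

Step 4
Reactants: 8 quinone C1 monoketal
Product: 9 (2E,4E,6E)-N-[(1S,6R)-2,2-dimethoxy-5-oxo-7-oxabicyclo[4.1.0]hept-3-en-3-yl]-8-methylnona-2,4,6-trienamide (5R,6S in ring A numbering)
Conditions: t-BuOOH, aq NaOH, N-benzylcinchoninium chloride (10 mol %), toluene, rt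
Reagents that add atoms: tert-butyl hydroperoxide, CC(C)(C)OO
Why: Asymmetric phase-transfer Weitz–Scheffer epoxidation, in which t-BuOO− ion-paired to the chiral ammonium cation adds to C6 of the only unsubstituted enone (C2=C3 is deactivated by its nitrogen donor and the trienamide is too poor an acceptor) and closes the cis-oxirane, so C5 (R) and C6 (S) are set together by the catalyst and recrystallisation remains available to raise enantiomeric purity.

Step 5
Reactants: 10 cyclopentane-1,3-dione
Product: 11 2-nitrocyclopentane-1,3-dione (enol form, 3-hydroxy-2-nitrocyclopent-2-en-1-one)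
Conditions: fuming HNO3, AcOH, 0–10 °C
Reagents that add atoms: nitric acid, O[N+](=O)[O-]
Why: Electrophilic nitration of the enol of a cyclic 1,3-dione at C2, its only nucleophilic carbon.

Step 6
Reactants: 11 2-nitrocyclopentane-1,3-dione
Product: 12 2-amino-3-hydroxycyclopent-2-en-1-one hydrochloride
Conditions: H2 (1 atm), Pd/C, HCl, EtOH, rt
Reagents that add atoms: hydrogen chloride, Cl
Why: Catalytic hydrogenation of the nitro group, with the amine trapped as its hydrochloride to prevent self-condensation and air oxidation, while the vinylogous-acid C=C is not reduced at this pressure.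

Step 7
Reactants: 12 2-amino-3-hydroxycyclopent-2-en-1-one hydrochloride; 13 diethylphosphonoacetic acid
Product: 14 diethyl {2-[(2-hydroxy-5-oxocyclopent-1-en-1-yl)amino]-2-oxoethyl}phosphonate
Conditions: EDC·HCl, Et3N, CH2Cl2, 0 °C → rt
Reagents that add atoms: none
Why: Carbodiimide amide coupling, in which the liberated C2 amine is the most nucleophilic site and any O-acyl isomer should migrate to nitrogen under the basic conditions.

Step 8
Reactants: 15 pyridine–sulfur trioxide complex (pyridinium-1-sulfonate)
Product: 16 potassium (1E,3E)-5-oxopenta-1,3-dien-1-olate (glutaconaldehyde potassium salt)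
Conditions: aq KOH, −20 → 40 °C
Reagents that add atoms: potassium hydroxide, [K+].[OH-]
Why: Zincke-type cleavage of an N-activated pyridinium, in which hydroxide adds at C2, the ring opens and hydrolysis of the N-sulfonated imine releases sulfamate and the all-trans enolate.

Step 9
Reactants: 16 glutaconaldehyde potassium salt
Product: 17 (2E,4E)-5-bromopenta-2,4-dienal
Conditions: Ph3PBr2, CH2Cl2, 0 °C → rt
Reagents that add atoms: dibromotriphenylphosphorane, BrP(Br)(c1ccccc1)(c1ccccc1)c1ccccc1
Why: Deoxybromination of a vinylogous carboxylate, in which O-phosphonium formation and bromide addition–elimination at C5 are driven by formation of Ph3P=O and should settle to the thermodynamically preferred E,E isomer.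

Step 10
Reactants: 14 ring B phosphonoacetamide; 17 (2E,4E)-5-bromopenta-2,4-dienal
Product: 19 (2E,4E,6E)-7-bromo-N-(2-hydroxy-5-oxocyclopent-1-en-1-yl)hepta-2,4,6-trienamide, via trilithiated phosphonoacetamide 18 (not isolated)
Conditions: 14, LiN(SiMe3)2 (3.1 equiv), THF, −78 °C; then 17, −78 → 0 °C; 1 M HCl to pH 3
Reagents that add atoms: none
Why: Horner–Wadsworth–Emmons olefination, in which the enol and amide protons are removed first so that the phosphonate carbanion of 18 is the only reactive nucleophile, attack at the non-enolisable aldehyde gives the E C2=C3 alkene, and the bromodiene geometry is preserved.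

Step 11
Reactants: 9 (5R,6S)-epoxyquinone C1 dimethyl ketal; 19 bromotrienamide
Product: 23 manumycin G C1 dimethyl ketal [(4S,5R,6S); C4 hydroxyl syn to the oxirane; all six chain alkenes E], via dilithium salt 20 (not isolated), via trienyllithium 21 (not isolated), via sodium amidate 22 (not isolated)
Conditions: 19, MeLi (2.0 equiv), THF, −78 °C; t-BuLi (2.0 equiv), −78 °C; separately 9, NaH (1.0 equiv), THF, 0 °C; combine at −78 °C, then −40 °C; AcOH quench
Reagents that add atoms: none
Why: Two equivalents of MeLi turn the enol O–H and amide N–H of 19 into lithium salts (20) that switch off both carbonyl groups and the trienamide as electrophiles, t-BuLi then effects bromine–lithium exchange at C1' with retention of the E geometry, and the sp2 carbanion of 21 attacks the C4 carbonyl of 22 in a polar 1,2-addition. The closest known reaction type is the addition of alkenyllithium reagents to 5,6-epoxy-1,4-benzoquinone 1-monoketals, combined with halogen–metal exchange on substrates whose acidic protons have been removed beforehand. No ring is closed. The only new stereocentre, C4, is controlled by the C5–C6 oxirane of the cup-shaped 7-oxabicyclo[4.1.0]heptenone: the nucleophile should approach on the face opposite the oxirane oxygen, which places the C4 hydroxyl syn to the epoxide (4S). The step needs site selectivity for C4 over C1, the oxirane carbons and C2 (conjugate addition): the dimethyl ketal removes C1 as a carbonyl, the hard lithium nucleophile at low temperature favours carbonyl over oxirane attack, and C2 is fully substituted and carries a nitrogen donor. Prior deprotonation of 9 with NaH keeps the valuable nucleophile from being spent as a base.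

Step 12
Reactants: 23 manumycin G C1 dimethyl ketal
Product: 24 manumycin G
Conditions: montmorillonite K10 clay (idealised Al2Si4O10(OH)2·nH2O), wet CH2Cl2, rt
Reagents that add atoms: water, O
Why: Acid-catalysed ketal hydrolysis on a mildly acidic clay surface, in which the C1 oxocarbenium should form faster than ionisation at C4 (a C4 cation would be destabilised by the adjacent oxirane and the electron-poor trienamide), so the oxirane, the tertiary alcohol and all three stereocentres are left untouched.

Compound list
1 | (E)-4-methylpent-2-enal | CC(C)/C=C/C=O | starting material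
2 | triethyl 4-phosphonocrotonate | CCOC(=O)/C=C/CP(=O)(OCC)OCC | starting material
3 | lithiated phosphonate (α-lithio derivative of 2) | CCOC(=O)/C=C/C([Li])P(=O)(OCC)OCC | intermediate
4 | ethyl (2E,4E,6E)-8-methylnona-2,4,6-trienoate | CC(C)/C=C/C=C/C=C/C(=O)OCC | intermediate
5 | 3-amino-4-methoxyphenol | COc1ccc(O)cc1N | starting material
6 | aluminium anilide (N,O-bis(dimethylaluminium) derivative of 5) | COc1ccc(O[Al](C)C)cc1N[Al](C)C | intermediate
7 | (2E,4E,6E)-N-(5-hydroxy-2-methoxyphenyl)-8-methylnona-2,4,6-trienamide | CC(C)/C=C/C=C/C=C/C(=O)Nc1cc(O)ccc1OC | intermediate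
8 | (2E,4E,6E)-N-(6,6-dimethoxy-3-oxocyclohexa-1,4-dien-1-yl)-8-methylnona-2,4,6-trienamide | CC(C)/C=C/C=C/C=C/C(=O)NC1=CC(=O)C=CC1(OC)OC | intermediate
9 | (2E,4E,6E)-N-[(1S,6R)-2,2-dimethoxy-5-oxo-7-oxabicyclo[4.1.0]hept-3-en-3-yl]-8-methylnona-2,4,6-trienamide | CC(C)/C=C/C=C/C=C/C(=O)NC1=CC(=O)[C@@H]2O[C@@H]2C1(OC)OC | intermediate
10 | cyclopentane-1,3-dione | O=C1CCC(=O)C1 | starting material
11 | 2-nitrocyclopentane-1,3-dione (enol form) | O=C1CCC(O)=C1[N+](=O)[O-] | intermediate
12 | 2-amino-3-hydroxycyclopent-2-en-1-one hydrochloride | NC1=C(O)CCC1=O.Cl | intermediate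
13 | diethylphosphonoacetic acid | CCOP(=O)(CC(=O)O)OCC | starting material
14 | diethyl {2-[(2-hydroxy-5-oxocyclopent-1-en-1-yl)amino]-2-oxoethyl}phosphonate | CCOP(=O)(CC(=O)NC1=C(O)CCC1=O)OCC | intermediate
15 | pyridine–sulfur trioxide complex | [O-]S(=O)(=O)[n+]1ccccc1 | starting material
16 | potassium (1E,3E)-5-oxopenta-1,3-dien-1-olate | [K+].[O-]/C=C/C=C/C=O | intermediate
17 | (2E,4E)-5-bromopenta-2,4-dienal | Br/C=C/C=C/C=O | intermediate
18 | trilithiated phosphonoacetamide (C-, N- and O-lithio derivative of 14) | CCOP(=O)(OCC)C([Li])C(=O)N([Li])C1=C(O[Li])CCC1=O | intermediate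
19 | (2E,4E,6E)-7-bromo-N-(2-hydroxy-5-oxocyclopent-1-en-1-yl)hepta-2,4,6-trienamide | Br/C=C/C=C/C=C/C(=O)NC1=C(O)CCC1=O | intermediate
20 | dilithium salt of 19 (N- and O-lithio) | Br/C=C/C=C/C=C/C(=O)N([Li])C1=C(O[Li])CCC1=O | intermediate
21 | trienyllithium (C7-lithio derivative of the dilithium salt, all E) | [Li]/C=C/C=C/C=C/C(=O)N([Li])C1=C(O[Li])CCC1=O | intermediate
22 | sodium amidate of 9 | CC(C)/C=C/C=C/C=C/C(=O)N([Na])C1=CC(=O)[C@@H]2O[C@@H]2C1(OC)OC | intermediate
23 | manumycin G C1 dimethyl ketal, (4S,5R,6S) | CC(C)/C=C/C=C/C=C/C(=O)NC1=C[C@@](O)(/C=C/C=C/C=C/C(=O)NC2=C(O)CCC2=O)[C@@H]2O[C@@H]2C1(OC)OC | intermediate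
24 | manumycin G, (4S,5R,6S) | CC(C)/C=C/C=C/C=C/C(=O)NC1=C[C@@](O)(/C=C/C=C/C=C/C(=O)NC2=C(O)CCC2=O)[C@@H]2O[C@@H]2C1=O | target

Total step count: 12.
Longest linear sequence: 6 steps (steps 5, 6, 7, 10, 11, 12). The sequence 1, 2, 3, 4, 11, 12 is of equal length.

Steps most likely to fail

Step 11.
- **What may go wrong:** The triply lithiated nucleophile may aggregate or precipitate. Bromine–lithium exchange may be outrun by proton transfer or by addition of t-BuLi to the polyene. The alkenyllithium may lose its geometry.
- **Change of approach:** The fallback forms the same bond but replaces the sp2 carbanion by a far less basic acetylide and sets the C1'=C2' geometry afterwards. It sets out from 14 and 9 and comes back to the route at 23.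
- **Nucleophile:** Commercial (E)-pent-2-en-4-yn-1-ol is oxidised with MnO2 to (E)-pent-2-en-4-ynal F1. Condensation of this aldehyde with 14 as in step 10 gives (2E,4E)-N-(2-hydroxy-5-oxocyclopent-1-en-1-yl)hepta-2,4-dien-6-ynamide F2. LiN(i-Pr)2 (3 equiv) then gives, by deprotonation only, the trilithium acetylide F3.
- **Coupling:** The acetylide is added to 22 (made from 9 as in step 11) on the face opposite the oxirane, to give the propargylic alcohol F4.
- **Alkene geometry:** Ruthenium-catalysed trans-hydrosilylation ([Cp*Ru(MeCN)3]PF6, (EtO)3SiH, CH2Cl2) gives the C2'-triethoxysilyl alkene F5. Protodesilylation with AgF in aqueous THF/MeOH gives 23.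

Step 4.
- **What may go wrong:** Facial selectivity of the ion-paired hydroperoxide may be poor. Partial deprotonation of the acidic amide N–H at the interface may slow turnover.
- **Change of approach:** The fallback gives up asymmetric catalysis for resolution. It sets out from 8 and comes back to the route at 9.
- **Sequence:** H2O2/K2CO3 in aqueous THF gives the racemic cis-epoxide F6. Its enantiomers are separated by preparative supercritical-fluid chromatography on an amylose-derived chiral phase, and the (5R,6S) enantiomer is 9.

Step 10.
- **What may go wrong:** The polyanion may attack the bromine-bearing terminus of the dienal by addition–elimination. Carbanion formation may also stay incomplete next to the amidate.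
- **Change of approach:** The fallback builds the chain before the amide. It sets out from 17 and comes back to the route at 19.
- **Sequence:** Wittig olefination with Ph3P=CHCO2Et gives ethyl (2E,4E,6E)-7-bromohepta-2,4,6-trienoate F7. Saponification with LiOH gives (2E,4E,6E)-7-bromohepta-2,4,6-trienoic acid F8. Carbodiimide coupling with 12 under the conditions of step 7 gives 19.

Further compounds
F1 | step 11 | (E)-pent-2-en-4-ynal | C#C/C=C/C=O
F2 | step 11 | (2E,4E)-N-(2-hydroxy-5-oxocyclopent-1-en-1-yl)hepta-2,4-dien-6-ynamide | C#C/C=C/C=C/C(=O)NC1=C(O)CCC1=O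
F3 | step 11 | trilithium acetylide of F2 | [Li]C#C/C=C/C=C/C(=O)N([Li])C1=C(O[Li])CCC1=O
F4 | step 11 | propargylic alcohol (C1'≡C2' analogue of 23, hydroxyl syn to the oxirane) | CC(C)/C=C/C=C/C=C/C(=O)NC1=C[C@@](O)(C#C/C=C/C=C/C(=O)NC2=C(O)CCC2=O)[C@@H]2O[C@@H]2C1(OC)OC
F5 | step 11 | C2'-triethoxysilyl alkene (silicon cis to C4 across C1'=C2') | CC(C)/C=C/C=C/C=C/C(=O)NC1=C[C@@](O)(/C=C(\[Si](OCC)(OCC)OCC)/C=C/C=C/C(=O)NC2=C(O)CCC2=O)[C@@H]2O[C@@H]2C1(OC)OC
F6 | step 4 | racemic cis-epoxide (racemate of 9) | CC(C)/C=C/C=C/C=C/C(=O)NC1=CC(=O)C2OC2C1(OC)OC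
F7 | step 10 | ethyl (2E,4E,6E)-7-bromohepta-2,4,6-trienoate | Br/C=C/C=C/C=C/C(=O)OCC
F8 | step 10 | (2E,4E,6E)-7-bromohepta-2,4,6-trienoic acid | Br/C=C/C=C/C=C/C(=O)O
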